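## Retrosynthetic overview

1. Target 24 comes from bis-silyl ether 23, whose C11–C12 bond (with 11S and 12E) is made from cyclopropyl aldehyde 11 and enyne 22 by a Ni(cod)2/chiral carbene aldehyde–alkyne reductive coupling.
2. Aldehyde 11: the eight-membered lactone (second ring formed) is closed by ring-closing metathesis of a pent-4-enoate; C7 is set by [Ir(cod)Cl]2/(R)-BINAP C–H allylation of a cyclopropylmethanol.
3. The cyclopropane (first ring formed) comes from Charette cyclopropanation of mono-silylated (E)-but-2-ene-1,4-diol.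
4. Enyne 22: C14 from (R)-glycidol, C15–C16 by acetylide opening of the epoxide, 16Z by semihydrogenation, C12 by one-carbon alkyne homologation of an α-silyloxy aldehyde.

Assumption: carbons are numbered C1 (lactone carbonyl) to C22 (chain methyl), with the cyclopropane CH2 as C9; the given SMILES then reads 4Z,7R,8R,10R,11S,12E,14S,16Z, and that enantiomer is made.

## Route

Step 1
Reactants: 1 (E)-but-2-ene-1,4-diol
Product: 2 (E)-4-{[tert-butyl(diphenyl)silyl]oxy}but-2-en-1-ol
Conditions: NaH (1.0 equiv), TBDPSCl (1.0 equiv), THF, 0 °C → rt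
Reagents that add atoms: tert-butyl(chloro)diphenylsilane CC(C)(C)[Si](Cl)(c1ccccc1)c1ccccc1
Why: Williamson-type O-silylation of the sparingly soluble mono-sodium alkoxide of the symmetrical diol stops after one hydroxyl, leaving the other free to direct the cyclopropanation.

Step 2
Reactants: 2 (E)-4-{[tert-butyl(diphenyl)silyl]oxy}but-2-en-1-ol
Product: 3 [(1R,2R)-2-({[tert-butyl(diphenyl)silyl]oxy}methyl)cyclopropyl]methanol
Conditions: Et2Zn (2.2 equiv), CH2I2 (4.4 equiv), DME, (4S,5S)-2-butyl-N,N,N′,N′-tetramethyl-1,3,2-dioxaborolane-4,5-dicarboxamide (1.2 equiv), CH2Cl2, −10 °C → rt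
Reagents that add atoms: diiodomethane ICI
Why: Charette asymmetric Simmons–Smith cyclopropanation: the zinc alkoxide of 2 held by the chiral dioxaborolane receives CH2 from bis(iodomethyl)zinc on one alkene face in a stereospecific syn addition, so the E-alkene gives the trans ring and the (4S,5S) controller (antipode of the one that turns cinnamyl alcohol into the 1S,2S product) sets C8 and C10 as R,R.

Step 3
Reactants: 3 [(1R,2R)-2-({[tert-butyl(diphenyl)silyl]oxy}methyl)cyclopropyl]methanol; 4 allyl acetate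
Product: 6 (1R)-1-[(1R,2R)-2-({[tert-butyl(diphenyl)silyl]oxy}methyl)cyclopropyl]but-3-en-1-ol, via cyclopropanecarbaldehyde 5 (not isolated)
Conditions: [Ir(cod)Cl]2 (2.5 mol %), (R)-BINAP (5 mol %), 4-chloro-3-nitrobenzoic acid (10 mol %), Cs2CO3 (20 mol %), THF, 100 °C, sealed tube
Reagents that add atoms: none
Why: Iridium-catalysed transfer-hydrogenative carbonyl allylation (Krische allylation), a C–H functionalisation of the carbinol carbon: the cyclometallated π-allyliridium benzoate complex dehydrogenates 3 to aldehyde 5 and then adds its allyl group through a closed chair transition state to the Re face under catalyst control (the (R)-BINAP antipode is the one that gives (R)-1-phenylbut-3-en-1-ol from benzyl alcohol), which sets C7 as R without touching the ring stereocentres.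

Step 4
Reactants: 6 (1R)-1-[(1R,2R)-2-({[tert-butyl(diphenyl)silyl]oxy}methyl)cyclopropyl]but-3-en-1-ol; 7 pent-4-enoic acid
Product: 8 (1R)-1-[(1R,2R)-2-({[tert-butyl(diphenyl)silyl]oxy}methyl)cyclopropyl]but-3-en-1-yl pent-4-enoate
Conditions: DCC, DMAP (cat.), CH2Cl2, 0 °C → rt
Reagents that add atoms: none
Why: Steglich esterification acylates the secondary alcohol at oxygen, so C7 keeps its configuration.

Step 5
Reactants: 8 (1R)-1-[(1R,2R)-2-({[tert-butyl(diphenyl)silyl]oxy}methyl)cyclopropyl]but-3-en-1-yl pent-4-enoate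
Product: 9 (5Z,8R)-8-[(1R,2R)-2-({[tert-butyl(diphenyl)silyl]oxy}methyl)cyclopropyl]-3,4,7,8-tetrahydro-2H-oxocin-2-one
Conditions: second-generation Grubbs catalyst (H2IMes)(PCy3)Cl2Ru=CHPh (10 mol %), 1,4-benzoquinone (20 mol %), CH2Cl2 (1 mM), 40 °C
Reagents that add atoms: none
Why: Ring-closing olefin metathesis joins the two terminal alkenes with loss of ethene; the eight-membered ring can only hold a Z alkene, and the C7 branch together with high dilution favours cyclisation over oligomerisation.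

Step 6
Reactants: 9 (5Z,8R)-8-[(1R,2R)-2-({[tert-butyl(diphenyl)silyl]oxy}methyl)cyclopropyl]-3,4,7,8-tetrahydro-2H-oxocin-2-one
Product: 10 (5Z,8R)-8-[(1R,2R)-2-(hydroxymethyl)cyclopropyl]-3,4,7,8-tetrahydro-2H-oxocin-2-one
Conditions: HF·pyridine, pyridine, THF, 0 °C → rt
Reagents that add atoms: none
Why: Fluoride-induced Si–O cleavage frees the primary C11 alcohol, and the pyridine-buffered medium leaves the lactone, the Z alkene and the cyclopropane alone.

Step 7
Reactants: 10 (5Z,8R)-8-[(1R,2R)-2-(hydroxymethyl)cyclopropyl]-3,4,7,8-tetrahydro-2H-oxocin-2-one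
Product: 11 (1R,2R)-2-[(2R,4Z)-8-oxo-3,6,7,8-tetrahydro-2H-oxocin-2-yl]cyclopropane-1-carbaldehyde
Conditions: Dess–Martin periodinane, CH2Cl2, 0 °C → rt
Reagents that add atoms: none
Why: Dess–Martin oxidation stops at the aldehyde under neutral conditions, and the cyclopropane carbon next to the carbonyl does not epimerise.

Step 8
Reactants: 12 (R)-glycidol, [(2R)-oxiran-2-yl]methanol
Product: 13 (2S)-2-{[(4-methoxyphenyl)methoxy]methyl}oxirane
Conditions: NaH, 4-methoxybenzyl chloride, Bu4NI (cat.), THF/DMF, 0 °C → rt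
Reagents that add atoms: 4-methoxybenzyl chloride COc1ccc(CCl)cc1
Why: Williamson etherification at the primary alkoxide leaves the epoxide and its stereocentre untouched (the descriptor changes from R to S only through the priority rules).

Step 9
Reactants: 13 (2S)-2-{[(4-methoxyphenyl)methoxy]methyl}oxirane; 14 hept-1-yne
Product: 16 (2S)-1-[(4-methoxyphenyl)methoxy]dec-4-yn-2-ol, via hept-1-yn-1-yllithium 15 (not isolated)
Conditions: n-BuLi, THF, −78 °C; BF3·OEt2; then 13, −78 °C
Reagents that add atoms: none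
Why: Yamaguchi–Hirao alkynylation: the lithium acetylide activated by BF3 opens the epoxide by SN2 attack at the unsubstituted carbon, which forms C15–C16 and leaves the C14 stereocentre of the chiral pool intact.

Step 10
Reactants: 16 (2S)-1-[(4-methoxyphenyl)methoxy]dec-4-yn-2-ol
Product: 17 (2S,4Z)-1-[(4-methoxyphenyl)methoxy]dec-4-en-2-ol
Conditions: H2 (1 atm), Pd/CaCO3 poisoned with Pb(OAc)2 (Lindlar catalyst), quinoline, EtOAc, rt
Reagents that add atoms: none
Why: Lindlar semihydrogenation adds H2 syn on the poisoned palladium surface and stops at the alkene, giving the 16Z geometry.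

Step 11
Reactants: 17 (2S,4Z)-1-[(4-methoxyphenyl)methoxy]dec-4-en-2-ol
Product: 18 tert-butyl({(2S,4Z)-1-[(4-methoxyphenyl)methoxy]dec-4-en-2-yl}oxy)dimethylsilane
Conditions: TBSCl, imidazole, DMF, rt
Reagents that add atoms: tert-butyl(chloro)dimethylsilane CC(C)(C)[Si](C)(C)Cl
Why: Standard imidazole-promoted silylation protects the secondary C14 hydroxyl without touching the stereocentre.

Step 12
Reactants: 18 tert-butyl({(2S,4Z)-1-[(4-methoxyphenyl)methoxy]dec-4-en-2-yl}oxy)dimethylsilane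
Product: 19 (2S,4Z)-2-{[tert-butyl(dimethyl)silyl]oxy}dec-4-en-1-ol
Conditions: DDQ, CH2Cl2/pH 7 phosphate buffer (10:1), 0 °C
Reagents that add atoms: none
Why: Oxidative cleavage of the electron-rich 4-methoxybenzyl ether by DDQ (hydride abstraction, then hydrolysis of the oxocarbenium ion) frees the primary alcohol while the silyl ether and the Z alkene survive.

Step 13
Reactants: 19 (2S,4Z)-2-{[tert-butyl(dimethyl)silyl]oxy}dec-4-en-1-ol
Product: 20 (2S,4Z)-2-{[tert-butyl(dimethyl)silyl]oxy}dec-4-enal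
Conditions: Dess–Martin periodinane, CH2Cl2, 0 °C → rt; used crude
Reagents that add atoms: none
Why: Dess–Martin oxidation gives the α-silyloxy aldehyde under mild non-basic conditions that avoid epimerisation at C14, and the aldehyde is used at once.

Step 14
Reactants: 20 (2S,4Z)-2-{[tert-butyl(dimethyl)silyl]oxy}dec-4-enal
Product: 22 tert-butyl(dimethyl){[(3S,5Z)-undec-5-en-1-yn-3-yl]oxy}silane, via 1-diazoalkene 21 (not isolated)
Conditions: Me3SiCHN2, LiN(iPr)2, THF, −78 °C; then 20, −78 → 0 °C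
Reagents that add atoms: (trimethylsilyl)diazomethane C[Si](C)(C)C=[N+]=[N-]
Why: Colvin rearrangement (Shioiri variant of the Seyferth–Gilbert homologation): addition of lithiated trimethylsilyldiazomethane, Peterson elimination to diazoalkene 21, loss of N2 and 1,2-hydride shift of the alkylidene carbene give the terminal alkyne at temperatures low enough to keep C14 intact.

Step 15
Reactants: 11 (1R,2R)-2-[(2R,4Z)-8-oxo-3,6,7,8-tetrahydro-2H-oxocin-2-yl]cyclopropane-1-carbaldehyde; 22 tert-butyl(dimethyl){[(3S,5Z)-undec-5-en-1-yn-3-yl]oxy}silane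
Product: 23 (5Z,8R)-8-{(1R,2R)-2-[(1S,2E,4S,6Z)-4-{[tert-butyl(dimethyl)silyl]oxy}-1-[(triethylsilyl)oxy]dodeca-2,6-dien-1-yl]cyclopropyl}-3,4,7,8-tetrahydro-2H-oxocin-2-one
Conditions: Ni(cod)2 (10 mol %), trans-1,3-bis(2-isopropylphenyl)-4,5-diphenylimidazolinium tetrafluoroborate (12 mol %, the antipode that furnishes 11S), KOtBu (12 mol %), Et3SiH (2 equiv), THF, 25 °C, 22 added over 2 h
Reagents that add atoms: triethylsilane CC[SiH](CC)CC
Why: Proposed new method: zerovalent nickel carrying a small C2-symmetric N-heterocyclic carbene binds alkyne 22 and aldehyde 11, oxidative cyclisation forms the C11–C12 bond at the unhindered alkyne terminus on the Si face of the aldehyde (ligand-controlled, setting 11S) to give an oxanickelacyclopentene, and Si–H σ-bond metathesis with Et3SiH followed by C–H reductive elimination places H cis to the new C–C bond (hence 12E) and leaves the 11-O-triethylsilyl ether; the closest known reaction type is the nickel/N-heterocyclic carbene/silane aldehyde–alkyne reductive coupling, which has not been shown as a catalyst-controlled diastereoselective union of a cyclopropanecarbaldehyde with a terminal propargylic silyl ether.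

Step 16
Reactants: 23 (5Z,8R)-8-{(1R,2R)-2-[(1S,2E,4S,6Z)-4-{[tert-butyl(dimethyl)silyl]oxy}-1-[(triethylsilyl)oxy]dodeca-2,6-dien-1-yl]cyclopropyl}-3,4,7,8-tetrahydro-2H-oxocin-2-one
Product: 24 (5Z,8R)-8-{(1R,2R)-2-[(1S,2E,4S,6Z)-1,4-dihydroxydodeca-2,6-dien-1-yl]cyclopropyl}-3,4,7,8-tetrahydro-2H-oxocin-2-one
Conditions: Bu4NF, AcOH (1:1, 5 equiv), THF, 0 °C → rt
Reagents that add atoms: none
Why: Buffered fluoride cleaves both silyl ethers by attack at silicon at near-neutral pH, which spares the lactone and the acid-sensitive cyclopropyl allylic alcohol and delivers the target.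

## Compound list

1 | (E)-but-2-ene-1,4-diol | OC/C=C/CO | starting material
2 | (E)-4-{[tert-butyl(diphenyl)silyl]oxy}but-2-en-1-ol | OC/C=C/CO[Si](c1ccccc1)(c1ccccc1)C(C)(C)C | intermediate
3 | [(1R,2R)-2-({[tert-butyl(diphenyl)silyl]oxy}methyl)cyclopropyl]methanol | CC(C)(C)[Si](c1ccccc1)(c1ccccc1)OC[C@@H]1C[C@H]1CO | intermediate
4 | allyl acetate (prop-2-en-1-yl acetate) | CC(=O)OCC=C | starting material
5 | (1R,2R)-2-({[tert-butyl(diphenyl)silyl]oxy}methyl)cyclopropane-1-carbaldehyde | CC(C)(C)[Si](c1ccccc1)(c1ccccc1)OC[C@@H]1C[C@H]1C=O | intermediate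
6 | (1R)-1-[(1R,2R)-2-({[tert-butyl(diphenyl)silyl]oxy}methyl)cyclopropyl]but-3-en-1-ol | CC(C)(C)[Si](c1ccccc1)(c1ccccc1)OC[C@@H]1C[C@H]1[C@H](O)CC=C | intermediate
7 | pent-4-enoic acid | OC(=O)CCC=C | starting material
8 | (1R)-1-[(1R,2R)-2-({[tert-butyl(diphenyl)silyl]oxy}methyl)cyclopropyl]but-3-en-1-yl pent-4-enoate | CC(C)(C)[Si](c1ccccc1)(c1ccccc1)OC[C@@H]1C[C@H]1[C@H](OC(=O)CCC=C)CC=C | intermediate
9 | (5Z,8R)-8-[(1R,2R)-2-({[tert-butyl(diphenyl)silyl]oxy}methyl)cyclopropyl]-3,4,7,8-tetrahydro-2H-oxocin-2-one | CC(C)(C)[Si](c1ccccc1)(c1ccccc1)OC[C@@H]1C[C@H]1[C@H]1C/C=C\CCC(=O)O1 | intermediate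
10 | (5Z,8R)-8-[(1R,2R)-2-(hydroxymethyl)cyclopropyl]-3,4,7,8-tetrahydro-2H-oxocin-2-one | OC[C@@H]1C[C@H]1[C@H]1C/C=C\CCC(=O)O1 | intermediate
11 | (1R,2R)-2-[(2R,4Z)-8-oxo-3,6,7,8-tetrahydro-2H-oxocin-2-yl]cyclopropane-1-carbaldehyde | O=C[C@@H]1C[C@H]1[C@H]1C/C=C\CCC(=O)O1 | intermediate
12 | (R)-glycidol, [(2R)-oxiran-2-yl]methanol | OC[C@@H]1CO1 | starting material
13 | (2S)-2-{[(4-methoxyphenyl)methoxy]methyl}oxirane | COc1ccc(COC[C@@H]2CO2)cc1 | intermediate
14 | hept-1-yne | CCCCCC#C | starting material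
15 | hept-1-yn-1-yllithium | [Li]C#CCCCCC | intermediate
16 | (2S)-1-[(4-methoxyphenyl)methoxy]dec-4-yn-2-ol | CCCCCC#CC[C@H](O)COCc1ccc(OC)cc1 | intermediate
17 | (2S,4Z)-1-[(4-methoxyphenyl)methoxy]dec-4-en-2-ol | CCCCC/C=C\C[C@H](O)COCc1ccc(OC)cc1 | intermediate
18 | tert-butyl({(2S,4Z)-1-[(4-methoxyphenyl)methoxy]dec-4-en-2-yl}oxy)dimethylsilane | CCCCC/C=C\C[C@H](O[Si](C)(C)C(C)(C)C)COCc1ccc(OC)cc1 | intermediate
19 | (2S,4Z)-2-{[tert-butyl(dimethyl)silyl]oxy}dec-4-en-1-ol | CCCCC/C=C\C[C@H](O[Si](C)(C)C(C)(C)C)CO | intermediate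
20 | (2S,4Z)-2-{[tert-butyl(dimethyl)silyl]oxy}dec-4-enal | CCCCC/C=C\C[C@H](O[Si](C)(C)C(C)(C)C)C=O | intermediate
21 | tert-butyl{[(3S,5Z)-1-diazoundeca-1,5-dien-3-yl]oxy}dimethylsilane | CCCCC/C=C\C[C@H](O[Si](C)(C)C(C)(C)C)C=C=[N+]=[N-] | intermediate
22 | tert-butyl(dimethyl){[(3S,5Z)-undec-5-en-1-yn-3-yl]oxy}silane | CCCCC/C=C\C[C@H](O[Si](C)(C)C(C)(C)C)C#C | intermediate
23 | (5Z,8R)-8-{(1R,2R)-2-[(1S,2E,4S,6Z)-4-{[tert-butyl(dimethyl)silyl]oxy}-1-[(triethylsilyl)oxy]dodeca-2,6-dien-1-yl]cyclopropyl}-3,4,7,8-tetrahydro-2H-oxocin-2-one | CCCCC/C=C\C[C@H](O[Si](C)(C)C(C)(C)C)/C=C/[C@H](O[Si](CC)(CC)CC)[C@@H]1C[C@H]1[C@H]1C/C=C\CCC(=O)O1 | intermediate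
24 | (5Z,8R)-8-{(1R,2R)-2-[(1S,2E,4S,6Z)-1,4-dihydroxydodeca-2,6-dien-1-yl]cyclopropyl}-3,4,7,8-tetrahydro-2H-oxocin-2-one | CCCCC/C=C\C[C@H](O)/C=C/[C@H](O)[C@@H]1C[C@H]1[C@H]1C/C=C\CCC(=O)O1 | target

## Step count and risks

Total step count: 16.
Longest linear sequence: 9 steps (1–7, 15, 16; the branch 8–14, 15, 16 is equally long).

Risk 1 – step 15 (the proposed new coupling). Possible failures are slow turnover, C–C bond formation at the internal alkyne carbon, ring opening of the cyclopropyl aldehyde by zerovalent nickel, or low selectivity at C11. The carbene antipode is fixed in a pilot run with cyclopropanecarbaldehyde (Mosher analysis); whichever one delivers Si-face addition is used. The fallback uses known chemistry, sets out from 22 and 11 and comes back at 24. Hydrozirconation of 22 with Cp2Zr(H)Cl in THF and quenching with I2 gives the E-alkenyl iodide tert-butyl{[(1E,3S,5Z)-1-iodoundeca-1,5-dien-3-yl]oxy}dimethylsilane F1. A Nozaki–Hiyama–Kishi reaction of F1 with 11 (CrCl2, catalytic NiCl2, a Kishi-type chiral sulfonamide ligand, THF) gives the allylic alcohol (5Z,8R)-8-{(1R,2R)-2-[(1S,2E,4S,6Z)-4-{[tert-butyl(dimethyl)silyl]oxy}-1-hydroxydodeca-2,6-dien-1-yl]cyclopropyl}-3,4,7,8-tetrahydro-2H-oxocin-2-one F2, with any 11R epimer removed by chromatography. Bu4NF/AcOH then cleaves the remaining silyl ether to give 24.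

Risk 2 – step 5 (ring-closing metathesis to the eight-membered lactone). Dimerisation or alkene migration may compete. The fallback sets out from 6 and comes back at 9.
- Et3SiCl/imidazole converts 6 into triethyl{[(1R)-1-[(1R,2R)-2-({[tert-butyl(diphenyl)silyl]oxy}methyl)cyclopropyl]but-3-en-1-yl]oxy}silane F3.
- Ozonolysis (O3, CH2Cl2, −78 °C; PPh3) gives (3R)-3-[(1R,2R)-2-({[tert-butyl(diphenyl)silyl]oxy}methyl)cyclopropyl]-3-[(triethylsilyl)oxy]propanal F4.
- 4-Bromobutanoic acid and PPh3 give (3-carboxypropyl)triphenylphosphonium bromide F5.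
- The ylide of F5 (NaN(SiMe3)2, THF, −78 °C) converts F4 in a Z-selective Wittig reaction into (4Z,7R)-7-[(1R,2R)-2-({[tert-butyl(diphenyl)silyl]oxy}methyl)cyclopropyl]-7-[(triethylsilyl)oxy]hept-4-enoic acid F6.
- AcOH/THF/H2O removes the triethylsilyl group to give (4Z,7R)-7-[(1R,2R)-2-({[tert-butyl(diphenyl)silyl]oxy}methyl)cyclopropyl]-7-hydroxyhept-4-enoic acid F7.
- Yamaguchi lactonisation (2,4,6-trichlorobenzoyl chloride, Et3N; then DMAP, toluene, high dilution, 80 °C) closes the lactone to 9.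

Risk 3 – step 3 (C–H allylation of the cyclopropylmethanol). Conversion or catalyst control over the C7 configuration may be insufficient on this substrate. The fallback sets out from 3 and comes back at 6. Dess–Martin oxidation of 3 gives aldehyde 5, this time isolated. Brown allylboration with (+)-Ipc2B(allyl) (the reagent from (−)-α-pinene, which gives (R)-1-phenylbut-3-en-1-ol from benzaldehyde) in Et2O at −78 °C, followed by NaOH/H2O2 work-up, gives 6. This fallback makes no compound outside the list (F0).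

Further compounds
F1 | step 15 | tert-butyl{[(1E,3S,5Z)-1-iodoundeca-1,5-dien-3-yl]oxy}dimethylsilane | CCCCC/C=C\C[C@H](O[Si](C)(C)C(C)(C)C)/C=C/I
F2 | step 15 | (5Z,8R)-8-{(1R,2R)-2-[(1S,2E,4S,6Z)-4-{[tert-butyl(dimethyl)silyl]oxy}-1-hydroxydodeca-2,6-dien-1-yl]cyclopropyl}-3,4,7,8-tetrahydro-2H-oxocin-2-one | CCCCC/C=C\C[C@H](O[Si](C)(C)C(C)(C)C)/C=C/[C@H](O)[C@@H]1C[C@H]1[C@H]1C/C=C\CCC(=O)O1
F3 | step 5 | triethyl{[(1R)-1-[(1R,2R)-2-({[tert-butyl(diphenyl)silyl]oxy}methyl)cyclopropyl]but-3-en-1-yl]oxy}silane | CC(C)(C)[Si](c1ccccc1)(c1ccccc1)OC[C@@H]1C[C@H]1[C@H](O[Si](CC)(CC)CC)CC=C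
F4 | step 5 | (3R)-3-[(1R,2R)-2-({[tert-butyl(diphenyl)silyl]oxy}methyl)cyclopropyl]-3-[(triethylsilyl)oxy]propanal | CC(C)(C)[Si](c1ccccc1)(c1ccccc1)OC[C@@H]1C[C@H]1[C@H](O[Si](CC)(CC)CC)CC=O
F5 | step 5 | (3-carboxypropyl)triphenylphosphonium bromide | OC(=O)CCC[P+](c1ccccc1)(c1ccccc1)c1ccccc1.[Br-]
F6 | step 5 | (4Z,7R)-7-[(1R,2R)-2-({[tert-butyl(diphenyl)silyl]oxy}methyl)cyclopropyl]-7-[(triethylsilyl)oxy]hept-4-enoic acid | CC(C)(C)[Si](c1ccccc1)(c1ccccc1)OC[C@@H]1C[C@H]1[C@H](O[Si](CC)(CC)CC)C/C=C\CCC(=O)O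
F7 | step 5 | (4Z,7R)-7-[(1R,2R)-2-({[tert-butyl(diphenyl)silyl]oxy}methyl)cyclopropyl]-7-hydroxyhept-4-enoic acid | CC(C)(C)[Si](c1ccccc1)(c1ccccc1)OC[C@@H]1C[C@H]1[C@H](O)C/C=C\CCC(=O)O
F0 | step 3 | none | none
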